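Ring A of the target carries hydrogen at C5 and C8 and oxygen at C6 and C7 and is fused to ring B through C4a–C8a. This is the pattern left when two terminal alkynes tethered through C1–C4 combine with one symmetrical heteroatom-bearing alkyne. The route therefore forms C4a–C8a, C5–C6 and C7–C8 in a single cobalt-mediated (2+2+2) cycloaddition of bis(pinacolatoboryl)acetylene with an enantiopure octa-1,7-diyn-3-one that already holds the C1 aryl and C2 silyloxymethyl stereocentres. Rings A and B close together; the two C–B bonds become the C6/C7 oxygens, and the C4 ketone then differentiates the two phenols and is transposed into the C3 enal.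

Key step: step 10

Remarks
- Ring positions are numbered as in the target throughout: C1 (CH–aryl), C2 (CH–CH2O), C3, C4, C4a, C5–C8, C8a; ring A is the benzo ring, ring B the C1–C4 ring, ring C the guaiacyl ring.
- The 1,2-trans target (1S,2R) needs the (5S,6R)-diyne, in which the aryl group and the CH2C(=O) branch are anti along the chain CH2O–C5–C6–C≡C. Propargyl-cation alkylations of chiral imide enolates favour the syn adduct, which maps onto the 1,2-cis ring, so C1 is set here by asymmetric conjugate alkynylation and C2 by auxiliary-controlled alkylation.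
- CIP descriptors change along the route without any change of geometry (silyl group on the alkyne; sp2 or sp3 C3); the SMILES strings are authoritative.

Step 1
Reactants: 1 4-(benzyloxy)-3-methoxybenzaldehyde; 2 Meldrum's acid
Product: 3 5-[4-(benzyloxy)-3-methoxybenzylidene]-2,2-dimethyl-1,3-dioxane-4,6-dione
Conditions: pyrrolidine (10 mol%), AcOH (10 mol%), PhMe, 50 °C
Reagents that add atoms: none
Why: Knoevenagel condensation of an aryl aldehyde with the strongly C–H acidic dione should give the doubly activated arylidene acceptor.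

Step 2
Reactants: 3 arylidene Meldrum's acid; 4 ethynyl(trimethyl)silane
Product: 5 5-[(1S)-1-[4-(benzyloxy)-3-methoxyphenyl]-3-(trimethylsilyl)prop-2-yn-1-yl]-2,2-dimethyl-1,3-dioxane-4,6-dione
Conditions: 4 (5 equiv), [Rh(OAc)(C2H4)2]2 (2.5 mol%), 3,5-Xyl-MeO-BIPHEP (5.5 mol%, the antipode that gives the 1S adduct), 1,4-dioxane, 15–25 °C
Reagents that add atoms: none
Why: Rhodium-catalysed enantioselective conjugate alkynylation, in which a monovalent rhodium acetylide adds 1,4 to the s-cis-locked arylidene and the chiral bisphosphine selects the alkene face, sets C1, while the bulky silyl group holds back alkyne oligomerisation.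

Step 3
Reactants: 5 alkynylated Meldrum's acid
Product: 6 (3S)-3-[4-(benzyloxy)-3-methoxyphenyl]-5-(trimethylsilyl)pent-4-ynoic acid
Conditions: DMF/H2O (10:1), 100 °C
Reagents that add atoms: water, O
Why: Neutral hydrolytic ring opening of the dioxanedione and decarboxylation of the resulting malonic acid should leave the C–Si bond and the benzylic propargylic centre untouched.

Step 4
Reactants: 6 pentynoic acid; 7 (4S)-4-benzyl-1,3-oxazolidin-2-one
Product: 9 (4S)-4-benzyl-3-[(3S)-3-[4-(benzyloxy)-3-methoxyphenyl]-5-(trimethylsilyl)pent-4-ynoyl]-1,3-oxazolidin-2-one, via mixed pivalic anhydride 8 (not isolated)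
Conditions: t-BuCOCl, Et3N, THF, −20 °C; then LiCl, 7, −20 °C → rt
Reagents that add atoms: none
Why: N-acylation of the oxazolidinone through a mixed anhydride, which is attacked at its less hindered acyl carbon, is the standard way to attach this auxiliary.

Step 5
Reactants: 9 N-acyl oxazolidinone; 10 tert-butyl bromoacetate
Product: 12 tert-butyl (3S,4S)-3-[(4S)-4-benzyl-2-oxo-1,3-oxazolidine-3-carbonyl]-4-[4-(benzyloxy)-3-methoxyphenyl]-6-(trimethylsilyl)hex-5-ynoate, via sodium enolate 11 (not isolated)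
Conditions: NaN(SiMe3)2 (1.1 equiv), THF, −78 °C; then 10, −78 → −40 °C
Reagents that add atoms: none
Why: Oxazolidinone-directed (Evans) enolate alkylation, in which the chelated sodium Z-enolate reacts on the face opposite the auxiliary benzyl group, sets C2; the existing C1 centre shields the same face with its aryl group under allylic 1,3-strain control (matched case), giving the anti arrangement needed for the 1,2-trans ring.

Step 6
Reactants: 12 alkylated imide
Product: 14 (4S)-4-[(1S)-1-[4-(benzyloxy)-3-methoxyphenyl]-3-(trimethylsilyl)prop-2-yn-1-yl]oxolan-2-one, via hydroxy ester 13 (not isolated)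
Conditions: LiBH4 (1.5 equiv), MeOH (1.5 equiv), THF, 0 °C; work-up; then TsOH·H2O (5 mol%), CH2Cl2, rt
Reagents that add atoms: none
Why: Reductive removal of the auxiliary with LiBH4, which spares the tert-butyl ester at 0 °C, followed by acid-catalysed lactonisation of the γ-hydroxy ester, should give the β-substituted butyrolactone with both centres untouched.

Step 7
Reactants: 14 butyrolactone
Product: 16 (3S,4S)-4-[4-(benzyloxy)-3-methoxyphenyl]-3-{[tert-butyl(dimethyl)silyl]oxymethyl}-N-methoxy-N-methyl-6-(trimethylsilyl)hex-5-ynamide, via hydroxy amide 15 (not isolated)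
Conditions: MeNH(OMe)·HCl (3 equiv), AlMe3 (3 equiv), CH2Cl2, 0 °C → rt; aq. KNaC4H4O6 work-up; then TBSCl, imidazole, DMF, 0 °C → rt
Reagents that add atoms: N,O-dimethylhydroxylamine hydrochloride, CNOC.Cl; tert-butyldimethylsilyl chloride, CC(C)(C)[Si](C)(C)Cl
Why: Aluminium amide aminolysis of the lactone gives the Weinreb amide, and immediate silylation of the freed primary alcohol blocks relactonisation.

Step 8
Reactants: 16 silylalkyne Weinreb amide
Product: 17 (3S,4R)-4-[4-(benzyloxy)-3-methoxyphenyl]-3-{[tert-butyl(dimethyl)silyl]oxymethyl}-N-methoxy-N-methylhex-5-ynamide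
Conditions: K2CO3 (0.3 equiv), MeOH, 0 °C → rt
Reagents that add atoms: none
Why: Carbonate-catalysed methanolysis cleaves only the C(sp)–Si bond, since the primary silyl ether, the amide and the weakly acidic C1–H are inert to it.

Step 9
Reactants: 17 terminal alkyne Weinreb amide; 18 ethynylmagnesium bromide
Product: 20 (5S,6R)-6-[4-(benzyloxy)-3-methoxyphenyl]-5-{[tert-butyl(dimethyl)silyl]oxymethyl}octa-1,7-diyn-3-one, via magnesium hemiaminal 19 (not isolated)
Conditions: 18 (0.5 M in THF, 4 equiv), THF, 0 °C; inverse quench into cold 1 M aq. NaHSO4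
Reagents that add atoms: none
Why: Weinreb ketone synthesis, in which the chelated tetrahedral adduct prevents over-addition; the acidic inverse quench protonates the released hydroxylamine before it can add to the terminal ynone, and excess reagent covers deprotonation of the substrate alkyne.

Step 10
Reactants: 20 chiral 1,7-diyne with ynone terminus; 21 bis(pinacolatoboryl)acetylene
Product: 22 (1S,2S)-1-[4-(benzyloxy)-3-methoxyphenyl]-2-{[tert-butyl(dimethyl)silyl]oxymethyl}-6,7-bis(4,4,5,5-tetramethyl-1,3,2-dioxaborolan-2-yl)-1,2,3,4-tetrahydronaphthalen-4-one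
Conditions: CpCo(CO)2 (15 mol%), 21 (3 equiv), degassed PhMe, 110 °C, hν (visible lamp), 20 added over 8 h by syringe pump
Reagents that add atoms: none
Why: Loss of CO from CpCo(CO)2 frees monovalent cobalt, which binds both alkynes of 20 and couples them oxidatively to a cobaltacyclopentadiene; this forms C4a–C8a and closes ring B as the six-membered carbocycle annulated to the metallacycle, enforced by the four-atom tether C1–C4. Coordination and insertion of 21, followed by reductive elimination, forms C5–C6 and C7–C8 and closes ring A as the new benzene ring. The closest known reaction type is the cobalt-mediated cocyclisation of α,ω-diynes with bis(silyl)- or boryl-substituted alkynes. No stereocentre is created, and the neutral, non-basic medium should leave the propargylic benzylic C1–H and C2 untouched. The step needs cross-cyclotrimerisation and not diyne oligomerisation, which is secured by the tether, by the low stationary concentration of the diyne and by an excess of the hindered diborylalkyne, which should not trimerise with itself under these conditions. Regiochemistry is no issue because 21 is symmetrical, so boron ends on C6 and C7 and hydrogen on C5 and C8.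

Step 11
Reactants: 22 diboryl tetralone
Product: 23 (1S,2S)-1-[4-(benzyloxy)-3-methoxyphenyl]-2-{[tert-butyl(dimethyl)silyl]oxymethyl}-6,7-dihydroxy-1,2,3,4-tetrahydronaphthalen-4-one
Conditions: NaBO3·4H2O (6 equiv), THF/H2O (1:1), rt; aq. NH4Cl work-up
Reagents that add atoms: sodium perborate, [Na+].[O-]OB=O
Why: Perborate ipso-oxidation of both aryl C–B bonds (boron ate complex, 1,2-aryl shift to oxygen) is mild enough for the ketone and the silyl ether and should give the catechol.

Step 12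
Reactants: 23 catechol
Product: 24 (1S,2S)-7-(benzyloxy)-1-[4-(benzyloxy)-3-methoxyphenyl]-2-{[tert-butyl(dimethyl)silyl]oxymethyl}-6-hydroxy-1,2,3,4-tetrahydronaphthalen-4-one
Conditions: BnBr (1.05 equiv), NaHCO3 (1.5 equiv), NaI (0.1 equiv), DMF, 40 °C
Reagents that add atoms: benzyl bromide, BrCc1ccccc1
Why: Only O7–H, para through C4a to the C4 carbonyl and therefore a vinylogous acid, is deprotonated by hydrogencarbonate, so the Williamson benzylation should go to O7 as it does with 3,4-dihydroxyaryl ketones.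

Step 13
Reactants: 24 O7-benzyl phenol
Product: 25 (1S,2S)-7-(benzyloxy)-1-[4-(benzyloxy)-3-methoxyphenyl]-2-{[tert-butyl(dimethyl)silyl]oxymethyl}-6-methoxy-1,2,3,4-tetrahydronaphthalen-4-one
Conditions: MeI (3 equiv), K2CO3 (2 equiv), DMF, rt
Reagents that add atoms: iodomethane, CI
Why: Williamson methylation of the remaining O6 phenol under carbonate conditions does not enolise the ketone.

Step 14
Reactants: 25 fully protected tetralone
Product: 26 (1S,2R)-7-(benzyloxy)-1-[4-(benzyloxy)-3-methoxyphenyl]-2-{[tert-butyl(dimethyl)silyl]oxymethyl}-3-[(E)-(dimethylamino)methylidene]-6-methoxy-1,2,3,4-tetrahydronaphthalen-4-one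
Conditions: t-BuOCH(NMe2)2 (3 equiv), PhMe, 100 °C
Reagents that add atoms: tert-butoxybis(dimethylamino)methane, CC(C)(C)OC(N(C)C)N(C)C
Why: Aminomethylenation of the only ketone α-methylene (C3) with an aminal ester installs the future formyl carbon as a vinylogous amide without touching C2.

Step 15
Reactants: 26 enaminone
Product: 29 (1S,2R)-7-(benzyloxy)-1-[4-(benzyloxy)-3-methoxyphenyl]-2-(hydroxymethyl)-6-methoxy-1,2-dihydronaphthalene-3-carbaldehyde, via amino alcohol 27 (not isolated), via silyl enal 28 (not isolated)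
Conditions: i-Bu2AlH (3 equiv), THF, −78 → 0 °C; then 2 M aq. HCl/THF (1:3), rt
Reagents that add atoms: water, O
Why: Reductive 1,3-carbonyl transposition of a β-amino enone: 1,2-hydride addition, acid-induced loss of the benzylic C4 hydroxyl pushed by the enamine nitrogen, and hydrolysis of the unsaturated iminium ion give the C3=C4 enal, while the same aqueous acid cleaves the primary silyl ether.

Step 16
Reactants: 29 hydroxy enal
Product: 30 [(1S,2R)-7-(benzyloxy)-1-[4-(benzyloxy)-3-methoxyphenyl]-3-formyl-6-methoxy-1,2-dihydronaphthalen-2-yl]methyl acetate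
Conditions: Ac2O (2 equiv), pyridine, DMAP (5 mol%), CH2Cl2, 0 °C → rt
Reagents that add atoms: acetic anhydride, CC(=O)OC(C)=O
Why: Acyl transfer to the only free hydroxyl, since both phenols are still benzylated.

Step 17
Reactants: 30 bis-benzyl acetate
Product: 31 [(1S,2R)-3-formyl-7-hydroxy-1-(4-hydroxy-3-methoxyphenyl)-6-methoxy-1,2-dihydronaphthalen-2-yl]methyl acetate (target)
Conditions: BCl3 (1 M in CH2Cl2, 5 equiv), C6HMe5 (6 equiv), CH2Cl2, −78 °C; MeOH quench at −78 °C
Reagents that add atoms: none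
Why: Lewis-acid debenzylation of both aryl benzyl ethers with pentamethylbenzene as cation scavenger should spare, at −78 °C, the acetate, the enal, the methyl ethers and the C3=C4 double bond that hydrogenolysis would reduce.

Compound list
1 | 4-(benzyloxy)-3-methoxybenzaldehyde (O-benzylvanillin) | COc1cc(C=O)ccc1OCc1ccccc1 | starting material
2 | 2,2-dimethyl-1,3-dioxane-4,6-dione (Meldrum's acid) | CC1(C)OC(=O)CC(=O)O1 | starting material
3 | 5-[4-(benzyloxy)-3-methoxybenzylidene]-2,2-dimethyl-1,3-dioxane-4,6-dione | COc1cc(C=C2C(=O)OC(C)(C)OC2=O)ccc1OCc1ccccc1 | intermediate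
4 | ethynyl(trimethyl)silane | C#C[Si](C)(C)C | starting material
5 | 5-[(1S)-1-[4-(benzyloxy)-3-methoxyphenyl]-3-(trimethylsilyl)prop-2-yn-1-yl]-2,2-dimethyl-1,3-dioxane-4,6-dione | C[Si](C)(C)C#C[C@H](c1ccc(OCc2ccccc2)c(OC)c1)C1C(=O)OC(C)(C)OC1=O | intermediate
6 | (3S)-3-[4-(benzyloxy)-3-methoxyphenyl]-5-(trimethylsilyl)pent-4-ynoic acid | C[Si](C)(C)C#C[C@H](c1ccc(OCc2ccccc2)c(OC)c1)CC(=O)O | intermediate
7 | (4S)-4-benzyl-1,3-oxazolidin-2-one | O=C1N[C@@H](Cc2ccccc2)CO1 | starting material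
8 | (3S)-3-[4-(benzyloxy)-3-methoxyphenyl]-5-(trimethylsilyl)pent-4-ynoic 2,2-dimethylpropanoic anhydride | C[Si](C)(C)C#C[C@H](c1ccc(OCc2ccccc2)c(OC)c1)CC(=O)OC(=O)C(C)(C)C | intermediate (not isolated)
9 | (4S)-4-benzyl-3-[(3S)-3-[4-(benzyloxy)-3-methoxyphenyl]-5-(trimethylsilyl)pent-4-ynoyl]-1,3-oxazolidin-2-one | C[Si](C)(C)C#C[C@H](c1ccc(OCc2ccccc2)c(OC)c1)CC(=O)N1[C@@H](Cc2ccccc2)COC1=O | intermediate
10 | tert-butyl bromoacetate | BrCC(=O)OC(C)(C)C | starting material
11 | sodium (Z)-enolate of imide 9 | [Na+].C[Si](C)(C)C#C[C@H](c1ccc(OCc2ccccc2)c(OC)c1)/C=C(\[O-])N1[C@@H](Cc2ccccc2)COC1=O | intermediate (not isolated)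
12 | tert-butyl (3S,4S)-3-[(4S)-4-benzyl-2-oxo-1,3-oxazolidine-3-carbonyl]-4-[4-(benzyloxy)-3-methoxyphenyl]-6-(trimethylsilyl)hex-5-ynoate | C[Si](C)(C)C#C[C@H](c1ccc(OCc2ccccc2)c(OC)c1)[C@@H](C(=O)N1[C@@H](Cc2ccccc2)COC1=O)CC(=O)OC(C)(C)C | intermediate
13 | tert-butyl (3S,4S)-4-[4-(benzyloxy)-3-methoxyphenyl]-3-(hydroxymethyl)-6-(trimethylsilyl)hex-5-ynoate | C[Si](C)(C)C#C[C@H](c1ccc(OCc2ccccc2)c(OC)c1)[C@@H](CO)CC(=O)OC(C)(C)C | intermediate (not isolated)
14 | (4S)-4-[(1S)-1-[4-(benzyloxy)-3-methoxyphenyl]-3-(trimethylsilyl)prop-2-yn-1-yl]oxolan-2-one | C[Si](C)(C)C#C[C@H](c1ccc(OCc2ccccc2)c(OC)c1)[C@@H]1CC(=O)OC1 | intermediate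
15 | (3S,4S)-4-[4-(benzyloxy)-3-methoxyphenyl]-3-(hydroxymethyl)-N-methoxy-N-methyl-6-(trimethylsilyl)hex-5-ynamide | C[Si](C)(C)C#C[C@H](c1ccc(OCc2ccccc2)c(OC)c1)[C@@H](CO)CC(=O)N(C)OC | intermediate (not isolated)
16 | (3S,4S)-4-[4-(benzyloxy)-3-methoxyphenyl]-3-{[tert-butyl(dimethyl)silyl]oxymethyl}-N-methoxy-N-methyl-6-(trimethylsilyl)hex-5-ynamide | C[Si](C)(C)C#C[C@H](c1ccc(OCc2ccccc2)c(OC)c1)[C@@H](CO[Si](C)(C)C(C)(C)C)CC(=O)N(C)OC | intermediate
17 | (3S,4R)-4-[4-(benzyloxy)-3-methoxyphenyl]-3-{[tert-butyl(dimethyl)silyl]oxymethyl}-N-methoxy-N-methylhex-5-ynamide | C#C[C@H](c1ccc(OCc2ccccc2)c(OC)c1)[C@@H](CO[Si](C)(C)C(C)(C)C)CC(=O)N(C)OC | intermediate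
18 | ethynylmagnesium bromide | C#C[Mg]Br | starting material
19 | bromomagnesium (3RS,5S,6R)-6-[4-(benzyloxy)-3-methoxyphenyl]-5-{[tert-butyl(dimethyl)silyl]oxymethyl}-3-[methoxy(methyl)amino]octa-1,7-diyn-3-olate | C#C[C@H](c1ccc(OCc2ccccc2)c(OC)c1)[C@@H](CO[Si](C)(C)C(C)(C)C)CC(O[Mg]Br)(C#C)N(C)OC | intermediate (not isolated)
20 | (5S,6R)-6-[4-(benzyloxy)-3-methoxyphenyl]-5-{[tert-butyl(dimethyl)silyl]oxymethyl}octa-1,7-diyn-3-one | C#C[C@H](c1ccc(OCc2ccccc2)c(OC)c1)[C@@H](CO[Si](C)(C)C(C)(C)C)CC(=O)C#C | intermediate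
21 | 1,2-bis(4,4,5,5-tetramethyl-1,3,2-dioxaborolan-2-yl)ethyne | CC1(C)OB(C#CB2OC(C)(C)C(C)(C)O2)OC1(C)C | starting material
22 | (1S,2S)-1-[4-(benzyloxy)-3-methoxyphenyl]-2-{[tert-butyl(dimethyl)silyl]oxymethyl}-6,7-bis(4,4,5,5-tetramethyl-1,3,2-dioxaborolan-2-yl)-1,2,3,4-tetrahydronaphthalen-4-one (target numbering) | COc1cc([C@H]2c3cc(B4OC(C)(C)C(C)(C)O4)c(B4OC(C)(C)C(C)(C)O4)cc3C(=O)C[C@@H]2CO[Si](C)(C)C(C)(C)C)ccc1OCc1ccccc1 | intermediate
23 | (1S,2S)-1-[4-(benzyloxy)-3-methoxyphenyl]-2-{[tert-butyl(dimethyl)silyl]oxymethyl}-6,7-dihydroxy-1,2,3,4-tetrahydronaphthalen-4-one (target numbering) | COc1cc([C@H]2c3cc(O)c(O)cc3C(=O)C[C@@H]2CO[Si](C)(C)C(C)(C)C)ccc1OCc1ccccc1 | intermediate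
24 | (1S,2S)-7-(benzyloxy)-1-[4-(benzyloxy)-3-methoxyphenyl]-2-{[tert-butyl(dimethyl)silyl]oxymethyl}-6-hydroxy-1,2,3,4-tetrahydronaphthalen-4-one (target numbering) | COc1cc([C@H]2c3cc(OCc4ccccc4)c(O)cc3C(=O)C[C@@H]2CO[Si](C)(C)C(C)(C)C)ccc1OCc1ccccc1 | intermediate
25 | (1S,2S)-7-(benzyloxy)-1-[4-(benzyloxy)-3-methoxyphenyl]-2-{[tert-butyl(dimethyl)silyl]oxymethyl}-6-methoxy-1,2,3,4-tetrahydronaphthalen-4-one (target numbering) | COc1cc([C@H]2c3cc(OCc4ccccc4)c(OC)cc3C(=O)C[C@@H]2CO[Si](C)(C)C(C)(C)C)ccc1OCc1ccccc1 | intermediate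
26 | (1S,2R)-7-(benzyloxy)-1-[4-(benzyloxy)-3-methoxyphenyl]-2-{[tert-butyl(dimethyl)silyl]oxymethyl}-3-[(E)-(dimethylamino)methylidene]-6-methoxy-1,2,3,4-tetrahydronaphthalen-4-one (target numbering) | COc1cc([C@H]2c3cc(OCc4ccccc4)c(OC)cc3C(=O)/C(=C/N(C)C)[C@@H]2CO[Si](C)(C)C(C)(C)C)ccc1OCc1ccccc1 | intermediate
27 | (1S,2R,4RS)-7-(benzyloxy)-1-[4-(benzyloxy)-3-methoxyphenyl]-2-{[tert-butyl(dimethyl)silyl]oxymethyl}-3-[(E)-(dimethylamino)methylidene]-6-methoxy-1,2,3,4-tetrahydronaphthalen-4-ol (target numbering) | COc1cc([C@H]2c3cc(OCc4ccccc4)c(OC)cc3C(O)/C(=C/N(C)C)[C@@H]2CO[Si](C)(C)C(C)(C)C)ccc1OCc1ccccc1 | intermediate (not isolated)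
28 | (1S,2R)-7-(benzyloxy)-1-[4-(benzyloxy)-3-methoxyphenyl]-2-{[tert-butyl(dimethyl)silyl]oxymethyl}-6-methoxy-1,2-dihydronaphthalene-3-carbaldehyde | COc1cc([C@H]2c3cc(OCc4ccccc4)c(OC)cc3C=C(C=O)[C@@H]2CO[Si](C)(C)C(C)(C)C)ccc1OCc1ccccc1 | intermediate (not isolated)
29 | (1S,2R)-7-(benzyloxy)-1-[4-(benzyloxy)-3-methoxyphenyl]-2-(hydroxymethyl)-6-methoxy-1,2-dihydronaphthalene-3-carbaldehyde | COc1cc([C@H]2c3cc(OCc4ccccc4)c(OC)cc3C=C(C=O)[C@@H]2CO)ccc1OCc1ccccc1 | intermediate
30 | [(1S,2R)-7-(benzyloxy)-1-[4-(benzyloxy)-3-methoxyphenyl]-3-formyl-6-methoxy-1,2-dihydronaphthalen-2-yl]methyl acetate | COc1cc([C@H]2c3cc(OCc4ccccc4)c(OC)cc3C=C(C=O)[C@@H]2COC(C)=O)ccc1OCc1ccccc1 | intermediate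
31 | [(1S,2R)-3-formyl-7-hydroxy-1-(4-hydroxy-3-methoxyphenyl)-6-methoxy-1,2-dihydronaphthalen-2-yl]methyl acetate (CNP0549177.1) | COc1cc([C@H]2c3cc(O)c(OC)cc3C=C(C=O)[C@@H]2COC(C)=O)ccc1O | target

Total step count: 17. Longest linear sequence: 17 steps (1 → 31); all other inputs are commercial.

Steps most likely to fail

Step 10. Oligomerisation of the diyne, or thermal decomposition of its electron-poor terminal ynone, may outrun insertion of the hindered diborylalkyne at the temperature the cobalt catalyst needs. The fallback sets out from 20 and returns at 22, and masks the C4 carbonyl at the alcohol level during the cycloaddition. 1,2-Reduction of the ynone (NaBH4, CeCl3·7H2O, MeOH, −40 °C) should give (3RS,5S,6R)-6-[4-(benzyloxy)-3-methoxyphenyl]-5-{[tert-butyl(dimethyl)silyl]oxymethyl}octa-1,7-diyn-3-ol F1, a thermally robust diyne with two electronically alike terminal alkynes. The same cobalt-mediated cocyclisation with 21 should then give the C4 carbinol (1S,2S,4RS)-6,7-diboryl tetralin-4-ol F2 as a pair of C4 epimers, and benzylic oxidation (MnO2, CH2Cl2, rt) should return ketone 22.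

Step 2. Conversion or enantioface selection may be insufficient with this electron-rich, less electrophilic arylidene, and the silylalkyne may oligomerise on rhodium. The fallback sets out from 3 and returns at 6, and replaces asymmetric catalysis by racemic addition and resolution. Uncatalysed 1,4-addition of (trimethylsilyl)ethynylmagnesium bromide F3 (from 4 and EtMgBr, THF, 0 °C) to 3 should give the racemic adduct F4, and DMF/H2O at 100 °C the racemic acid F5. Fractional crystallisation of a diastereomeric ammonium salt, for example the salt F6 of the (3S)-acid with the appropriate 1-phenylethylamine enantiomer (amine and solvent to be chosen by screening), followed by acidification, should return (3S)-acid 6.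

Step 15. The vinylogous amide may be reduced 1,4 or over-reduced, or ionisation and hydrolysis may stall and give mixtures of amino alcohol, silyl enal and desilylated material. The fallback sets out from 25 and returns at 29, and builds the enal by alkene formylation instead of carbonyl transposition. NaBH4 (MeOH/THF, 0 °C) should reduce the ketone to the (1S,2S,4RS)-C4 alcohol F7, and TsOH (cat., PhMe, 60 °C) should dehydrate it to the (1S,2S)-1,2-dihydronaphthalene F8. Vilsmeier–Haack formylation of this electron-rich styrene at C3 (POCl3, DMF, 0 → 50 °C) should give the unsaturated iminium chloride F9 (not isolated), whose hydrolysis with aq. NaOAc gives silyl enal 28. Treatment with 2 M aq. HCl/THF, as in the second stage of step 15, then gives 29.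

Further compounds
F1 | step 10 | (3RS,5S,6R)-6-[4-(benzyloxy)-3-methoxyphenyl]-5-{[tert-butyl(dimethyl)silyl]oxymethyl}octa-1,7-diyn-3-ol | C#C[C@H](c1ccc(OCc2ccccc2)c(OC)c1)[C@@H](CO[Si](C)(C)C(C)(C)C)CC(O)C#C
F2 | step 10 | (1S,2S,4RS)-1-[4-(benzyloxy)-3-methoxyphenyl]-2-{[tert-butyl(dimethyl)silyl]oxymethyl}-6,7-bis(4,4,5,5-tetramethyl-1,3,2-dioxaborolan-2-yl)-1,2,3,4-tetrahydronaphthalen-4-ol (target numbering) | COc1cc([C@H]2c3cc(B4OC(C)(C)C(C)(C)O4)c(B4OC(C)(C)C(C)(C)O4)cc3C(O)C[C@@H]2CO[Si](C)(C)C(C)(C)C)ccc1OCc1ccccc1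
F3 | step 2 | (trimethylsilyl)ethynylmagnesium bromide | C[Si](C)(C)C#C[Mg]Br
F4 | step 2 | racemic 5-[1-[4-(benzyloxy)-3-methoxyphenyl]-3-(trimethylsilyl)prop-2-yn-1-yl]-2,2-dimethyl-1,3-dioxane-4,6-dione | C[Si](C)(C)C#CC(c1ccc(OCc2ccccc2)c(OC)c1)C1C(=O)OC(C)(C)OC1=O
F5 | step 2 | racemic 3-[4-(benzyloxy)-3-methoxyphenyl]-5-(trimethylsilyl)pent-4-ynoic acid | C[Si](C)(C)C#CC(c1ccc(OCc2ccccc2)c(OC)c1)CC(=O)O
F6 | step 2 | 1-phenylethylammonium (3S)-3-[4-(benzyloxy)-3-methoxyphenyl]-5-(trimethylsilyl)pent-4-ynoate (configuration of the enantiopure amine not encoded in the SMILES) | C[Si](C)(C)C#C[C@H](c1ccc(OCc2ccccc2)c(OC)c1)CC(=O)[O-].CC([NH3+])c1ccccc1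
F7 | step 15 | (1S,2S,4RS)-7-(benzyloxy)-1-[4-(benzyloxy)-3-methoxyphenyl]-2-{[tert-butyl(dimethyl)silyl]oxymethyl}-6-methoxy-1,2,3,4-tetrahydronaphthalen-4-ol (target numbering) | COc1cc([C@H]2c3cc(OCc4ccccc4)c(OC)cc3C(O)C[C@@H]2CO[Si](C)(C)C(C)(C)C)ccc1OCc1ccccc1
F8 | step 15 | (1S,2S)-7-(benzyloxy)-1-[4-(benzyloxy)-3-methoxyphenyl]-2-{[tert-butyl(dimethyl)silyl]oxymethyl}-6-methoxy-1,2-dihydronaphthalene | COc1cc([C@H]2c3cc(OCc4ccccc4)c(OC)cc3C=C[C@@H]2CO[Si](C)(C)C(C)(C)C)ccc1OCc1ccccc1
F9 | step 15 | N-{[(1S,2R)-7-(benzyloxy)-1-[4-(benzyloxy)-3-methoxyphenyl]-2-{[tert-butyl(dimethyl)silyl]oxymethyl}-6-methoxy-1,2-dihydronaphthalen-3-yl]methylidene}-N-methylmethanaminium chloride | COc1cc([C@H]2c3cc(OCc4ccccc4)c(OC)cc3C=C(C=[N+](C)C)[C@@H]2CO[Si](C)(C)C(C)(C)C)ccc1OCc1ccccc1.[Cl-]
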